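## Structural features

Mururin C (16) is a 2-arylbenzofuran: a benzo ring A fused to a furan whose C2 carries a 3,4-dihydroxy-5-methoxyphenyl ring C and whose C3 carries a formyl group. Ring A bears a methoxy group at C7, next to the ring oxygen, and a 3-hydroxypropyl chain at C5, so it is a dihydroferulate-type C6–C3 unit. The target has no stereocentre. The only stereocentres of the plan are the neighbouring C2 and C3 of a 2,3-dihydrobenzofuran intermediate, and both are erased on aromatisation. The fragile groups are the free catechol (attacked by quinone oxidants and MnO2), the aryl aldehyde, and the primary alcohol, which must be told apart from a second, benzofuran-bound CH2OH that appears on the way. The real difficulty is the fully substituted C2–C3 edge of the furan: an aryl group at C2 beside a one-carbon unit at the aldehyde oxidation level at C3, built regiospecifically onto a ring A of fixed substitution. The feature used is that C2 is bound to O1 and to ring C at once. In a benzyl ether between the ring A phenol oxygen and the ring C benzylic carbon, the OCH2 hydrogens are activated by both neighbours and lie 1,5 to a carbene placed on the arylacetate carbon that becomes C3.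

## Logic of the disconnections

16 ⇒ 15. The two O–CH2Ph bonds on ring C are cut. The catechol would not survive the quinone and MnO2 oxidations, so it stays masked to the end. The gain is a robust, non-phenolic ring C in every earlier step. The demand is benzyl removal beside an aryl aldehyde, a primary alcohol and two methyl ethers, which rules out hydrogenation and calls for a cold Lewis-acid cleavage with a cation scavenger.

15 ⇒ 14. No skeletal bond is cut; the C3 formyl group is traced back to CH2OH. Both carbinols of 14 then come from one reduction and differ only in that one is conjugated to the furan. The demand is an oxidant that touches only the benzofuran-3-ylmethanol and stops at the aldehyde.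

14 ⇒ 13. The two C–OH carbons are traced back to two methyl esters. Esters are spectators that pass through the carbene and quinone steps unchanged. The demand is a hydride reagent strong enough for the deactivated C3 ester and harmless to benzyl and methyl ethers.

13 ⇒ 12. The C2=C3 π bond is exchanged for a C2–H and a C3–H bond. This turns the furan edge into two sp3 carbons that can be joined by a σ-bond-forming step. The demand is a dehydrogenation that starts at the doubly activated C2–H and converges both diastereomers of 12.

12 ⇒ 11. The C2–C3 bond is cut and the dihydrofuran ring opens. C3 becomes a diazo carbon and C2 becomes the OCH2 carbon of a benzyl ether. The cut is made here because C2 carries O1 and ring C, so its C–H bond is the most hydridic one and the only one 1,5 to the carbene. The bicycle falls to two simple arenes joined by an ether, and the C3 substituent arrives as an ester that maps onto the aldehyde. The demand is site selectivity over the other activated C–H bonds and suppression of bimolecular carbene reactions.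

11 ⇒ 10. The C=N2 unit is removed and the arylacetate CH2 is restored. The demand is a diazo transfer that addresses only the arylacetate CH2 and not the propanoate α-CH2.

10 ⇒ 5 + 9. The O–CH2 bond of the ring A/ring C benzyl ether (the future O1–C2 bond) is cut. This is the convergent point: two halves of similar size. The demand is O-alkylation of a phenol flanked on both sides without relactonisation. Both esters of 5 must carry the same alkyl group, so that no alkoxide or alcohol step can scramble them.

9 ⇒ 8 ⇒ 7 ⇒ 6. The C–Br bond, then the carbinol C–H, then the two O–benzyl bonds are removed. This leads to a commercial benzaldehyde with the ring C oxygen pattern in place. The demands are routine: exhaustive O-benzylation and a bromide reactive enough for the hindered phenol.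

5 ⇒ 4 ⇒ 3. The methyl ester C–O bond is traced to a lactone, and the benzylic C–H to a C–OH. An arylacetic unit is most easily introduced at the glycolate level. The demand is removal of a benzylic hydroxyl next to an ester, and opening of the lactone by methanol so that both esters are methyl.

3 ⇒ 1 + 2. The aryl–carbon bond ortho to the phenol is cut. The phenol of 1 has one free ortho position, which is the carbon that becomes C3a. The demand is ortho selectivity over the position para to the methoxy group, which is met by delivering 2 within a titanium phenoxide chelate.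

## Other disconnections considered

Alternative 1: The cut removes the C2–C1′ bond and the bond from C3 to the formyl carbon together and closes no ring. It leaves the 2,3-unsubstituted benzofuran A1 (tert-butyl[3-(7-methoxybenzofuran-5-yl)propoxy]dimethylsilane) and the ring C pinacol boronate A2 (2-[3-methoxy-4,5-bis(methoxymethoxy)phenyl]-4,4,5,5-tetramethyl-1,3,2-dioxaborolane).
- Forward step: A1 would be lithiated at C2 and added to A2. The ate complex reacts like an enol ether: the dimethoxycarbenium ion from HC(OMe)3 and BF3·OEt2 would attack C3 and ring C would migrate from boron to C2. NaOH/H2O2 and then PPTS would re-form the furan and give acetal A3.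
- In favour: two C–C bonds form in one operation and the plan is highly convergent. The C3 carbon arrives at the aldehyde oxidation level. The MOM, TBS and acetal groups are all acid-labile, so one acid treatment could finish the synthesis. No diazo compound is needed.
- Against: A1 needs a benzofuran synthesis of its own. The cascade is intermolecular, so side paths have no geometric constraint against them: attack of the carbenium ion on ring C of A2 at the boron-bearing carbon, loss of MOM groups to BF3, and elimination of methanol from the acetal during the basic oxidation. An oxocarbenium ion is also a less secure trigger for this shift than the carbene is for its insertion.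
- Comparison: both plans pass through a stage with sp3 C2 and C3 that is aromatised afterwards, so they are equal on that point. Mechanistically the chosen plan is the more predictable, because its regiochemistry is set by ring size in an intramolecular step. After the key step the alternative is better (one deprotection against four steps). Over the whole route the two should come out similar once the preparation of A1 is counted.

Alternative 2: The cut is the C7–C7a bond of ring A, so ring A is grown on a preformed 2-arylfuran. The precursor is the Stobbe half-ester A4 ((E)-4-{5-[3,4-bis(benzyloxy)-5-methoxyphenyl]furan-3-yl}-3-(methoxycarbonyl)but-3-enoic acid).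
- Forward step: Ac2O with NaOAc would turn the acid of A4 into a mixed anhydride. Its acyl carbon attacks the free α-position of the furan, and enolisation and acetylation give the 7-acetoxybenzofuran-5-carboxylate A5.
- In favour: the chemistry is classical, cheap and free of azides and metal carbenes. In reliability and safety of the key step itself this plan is the equal or the better of the chosen one. The 5,7-relationship of carbon and oxygen on ring A follows from the mode of construction.
- Against: A5 has none of the three ring substituents in final form. C3 is unsubstituted and must be formylated late, in competition with the electron-rich ring C. The C7 acetate must be exchanged for a methyl ether. The C5 ester must be extended by two carbons and reduced, while benzyl ethers forbid a simple hydrogenation of an olefination product. A4 also rests on a 3,5-disubstituted furan aldehyde that is not readily available.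
- Comparison: the chosen plan brings every ring A substituent in from a C6–C3 phenylpropanoid and only closes the furan. The alternative closes the benzene ring and then corrects three positions. Both key steps close one ring and form one skeletal bond, so they are equal there. In step economy the alternative is clearly worse, with about twice as many operations after A5 as after 12.

Alternative 3: The cut is the O1–C2 bond, preceded by the bond from C3 to the aroyl carbon. The precursor is the 3-aroyl lactone A6 (methyl 3-{3-[3,4-bis(benzyloxy)-5-methoxybenzoyl]-7-methoxy-2-oxo-2,3-dihydrobenzofuran-5-yl}propanoate), which would come from C-aroylation of lactone 4.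
- Forward step: in methanolic HCl the lactone would open to the methyl ester, the freed phenol would add to the aroyl ketone and water would be lost. This gives the benzofuran diester A7, which has the same structure as 13.
- In favour: it branches from 4 and should reach 13 in two operations, where the chosen plan needs the methanolysis and steps 6 to 9. It needs no sulfonyl azide, diazo compound, dirhodium catalyst or quinone, and it never makes stereocentres that are destroyed again. On step economy, reagent hazard and cost it is the better plan.
- Against: C- versus O-aroylation of the lactone enolate must be controlled, or an O-to-C acyl shift arranged. During methanolysis, attack at the ketone carbonyl (retro-Claisen loss of the aroyl group) competes with lactone opening. The benzyl ethers must withstand hot methanolic acid.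
- Comparison: the two plans share everything up to 4 and from 13 onward and differ only in how the C2–C3–O1 unit is assembled. The alternative does it by acylation and cyclodehydration at the carbonyl level. The chosen plan does it by C–H insertion at the sp3 level followed by dehydrogenation, which gives a C–C bond under neutral conditions with built-in regiocontrol. The alternative is shorter and is therefore held in reserve as the fallback for step 8.

Key step: step 8

Remark on the chemistry: both esters are carried as methyl esters (the diazoacetate is the methyl, not the ethyl, ester), because the lactone is opened by methanol and a mixed ethyl/methyl diester would be scrambled by any alkoxide; the ethyl group of 2 leaves as ethanol on lactonisation, and the cis or trans outcome of the insertion is immaterial because step 9 removes both centres.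

## Route

Step 1
Reactants: 1 methyl 3-(4-hydroxy-3-methoxyphenyl)propanoate (methyl dihydroferulate); 2 ethyl glyoxylate
Product: 3 ethyl 2-hydroxy-2-[2-hydroxy-3-methoxy-5-(3-methoxy-3-oxopropyl)phenyl]acetate (racemic)
Conditions: TiCl4 (1.2 equiv), CH2Cl2, −30 °C; then 2 (1.3 equiv, freshly cracked), −30 → 0 °C
Reagents that add atoms: none
Why: Ortho-selective Friedel–Crafts hydroxyalkylation of a phenol: the aryloxytitanium trichloride binds the glyoxylate and delivers it through a cyclic transition state to the only free ortho position. The new carbinol centre forms as the racemate and is removed in step 2.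

Step 2
Reactants: 3 ethyl 2-hydroxy-2-[2-hydroxy-3-methoxy-5-(3-methoxy-3-oxopropyl)phenyl]acetate
Product: 5 methyl 3-[4-hydroxy-3-methoxy-5-(2-methoxy-2-oxoethyl)phenyl]propanoate, via lactone 4 (not isolated)
Conditions: Et3SiH (3 equiv), TFA/CH2Cl2, 0 → 40 °C; evaporate; MeOH, H2SO4 (cat.), reflux; NaHCO3 before concentration
Reagents that add atoms: methanol, CO
Why: Ionic hydrogenation: TFA ionises the benzylic carbinol to a cation stabilised by the ortho oxygen (ortho-quinone methide character) and Et3SiH delivers hydride, while the acid closes lactone 4 with loss of ethanol. Acid-catalysed methanolysis (Fischer-type transesterification) then opens the aryl ester and converges the lactone and any uncyclised ethyl ester on the dimethyl diester 5.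

Step 3
Reactants: 6 3,4-dihydroxy-5-methoxybenzaldehyde (5-hydroxyvanillin)
Product: 7 3,4-bis(benzyloxy)-5-methoxybenzaldehyde
Conditions: BnBr (2.3 equiv), K2CO3, DMF, 60 °C
Reagents that add atoms: benzyl bromide, BrCc1ccccc1
Why: Williamson etherification of both phenols; the aldehyde is inert to carbonate.

Step 4
Reactants: 7 3,4-bis(benzyloxy)-5-methoxybenzaldehyde
Product: 8 [3,4-bis(benzyloxy)-5-methoxyphenyl]methanol
Conditions: NaBH4, MeOH/THF, 0 °C
Reagents that add atoms: none
Why: Borohydride reduction of an aryl aldehyde to the benzylic alcohol.

Step 5
Reactants: 8 [3,4-bis(benzyloxy)-5-methoxyphenyl]methanol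
Product: 9 1,2-bis(benzyloxy)-5-(bromomethyl)-3-methoxybenzene
Conditions: PBr3 (0.4 equiv), CH2Cl2, 0 °C
Reagents that add atoms: phosphorus tribromide, BrP(Br)Br
Why: The benzylic alcohol is activated as a phosphite ester and displaced by bromide (SN2); aryl benzyl and methyl ethers tolerate the brief acidic conditions at 0 °C.

Step 6
Reactants: 5 methyl 3-[4-hydroxy-3-methoxy-5-(2-methoxy-2-oxoethyl)phenyl]propanoate; 9 1,2-bis(benzyloxy)-5-(bromomethyl)-3-methoxybenzene
Product: 10 methyl 3-[4-{[3,4-bis(benzyloxy)-5-methoxybenzyl]oxy}-3-methoxy-5-(2-methoxy-2-oxoethyl)phenyl]propanoate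
Conditions: K2CO3, DMF, rt
Reagents that add atoms: none
Why: Williamson ether synthesis: the phenoxide of 5 displaces bromide from the reactive benzylic bromide. The open ester phenoxide is favoured over the lactone plus methoxide and is trapped irreversibly by alkylation.

Step 7
Reactants: 10 methyl 3-[4-{[3,4-bis(benzyloxy)-5-methoxybenzyl]oxy}-3-methoxy-5-(2-methoxy-2-oxoethyl)phenyl]propanoate
Product: 11 methyl 3-[4-{[3,4-bis(benzyloxy)-5-methoxybenzyl]oxy}-3-(1-diazo-2-methoxy-2-oxoethyl)-5-methoxyphenyl]propanoate
Conditions: p-ABSA (1.3 equiv), DBU (1.5 equiv), MeCN, 0 °C → rt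
Reagents that add atoms: 4-acetamidobenzenesulfonyl azide (p-ABSA), CC(=O)Nc1ccc(cc1)S(=O)(=O)N=[N+]=[N-]
Why: Regitz diazo transfer: DBU deprotonates only the arylacetate CH2 (benzylic and α to the ester), the enolate attacks the terminal azide nitrogen and the triazene collapses to the diazo ester and the sulfonamide. The propanoate α-CH2 is too weakly acidic to react.

Step 8
Reactants: 11 methyl 3-[4-{[3,4-bis(benzyloxy)-5-methoxybenzyl]oxy}-3-(1-diazo-2-methoxy-2-oxoethyl)-5-methoxyphenyl]propanoate
Product: 12 methyl (2R*,3S*)-2-[3,4-bis(benzyloxy)-5-methoxyphenyl]-7-methoxy-5-(3-methoxy-3-oxopropyl)-2,3-dihydrobenzofuran-3-carboxylate (cis, racemic, one enantiomer drawn)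
Conditions: Rh2(OAc)4 (1 mol %), CH2Cl2, 4 Å MS, 40 °C, slow addition of 11
Reagents that add atoms: none
Why: Rh2(OAc)4 adds to the diazo carbon of 11, N2 leaves, and a donor–acceptor rhodium carbene flanked by ring A and the ester results. Its electrophilic carbon takes up a hydridic hydrogen of the OCH2 group of the ring A/ring C benzyl ether through a three-centre, asynchronous transition state; the developing positive charge on that carbon is absorbed by the O1 lone pair and by the para-alkoxy ring C, and the C2–C3 bond forms in the same event with release of the catalyst. The closest known reaction type is the dirhodium-catalysed intramolecular C–H insertion of ortho-benzyloxy aryldiazoacetates to 2-aryl-2,3-dihydrobenzofuran-3-carboxylates. The dihydrofuran ring closes by 1,5-insertion (carbene carbon, two ring A carbons, oxygen, CH2), the only mode that brings an activated C–H bond to the carbene without strain. C2 and C3 are created together, and their relative configuration is set by the orientation of ring C relative to the ester in the insertion transition state; the cis isomer is expected to predominate, the achiral catalyst gives the racemate, and any trans isomer is carried on because step 9 removes both centres. The selectivity needed is for this CH2 group over the CH2 groups of the benzyl protecting ethers, the methoxy groups and the arene π systems. It is secured by geometry (the protecting-group and ring C C–H bonds are far away and the ring A methoxy group is held away by the rigid arene), by the double activation of the target C–H bond, and by the tempered reactivity of a donor–acceptor carbene. Slow addition at high dilution and molecular sieves suppress carbene dimerisation and O–H insertion of water.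

Step 9
Reactants: 12 methyl (2R*,3S*)-2-[3,4-bis(benzyloxy)-5-methoxyphenyl]-7-methoxy-5-(3-methoxy-3-oxopropyl)-2,3-dihydrobenzofuran-3-carboxylate
Product: 13 methyl 2-[3,4-bis(benzyloxy)-5-methoxyphenyl]-7-methoxy-5-(3-methoxy-3-oxopropyl)benzofuran-3-carboxylate
Conditions: DDQ (1.5 equiv), 1,4-dioxane, 100 °C
Reagents that add atoms: none
Why: Quinone dehydrogenation by hydride abstraction: DDQ removes hydride from C2, which is benzylic to the para-alkoxy ring C and α to O1, and loss of the acidic C3 proton gives the aromatic furan. Cis and trans isomers converge, and the O-benzyl CH2 groups lack this double activation.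

Step 10
Reactants: 13 methyl 2-[3,4-bis(benzyloxy)-5-methoxyphenyl]-7-methoxy-5-(3-methoxy-3-oxopropyl)benzofuran-3-carboxylate
Product: 14 3-{2-[3,4-bis(benzyloxy)-5-methoxyphenyl]-3-(hydroxymethyl)-7-methoxybenzofuran-5-yl}propan-1-ol
Conditions: i-Bu2AlH (DIBAL-H, 5 equiv), CH2Cl2, −78 → 0 °C; aq. potassium sodium tartrate
Reagents that add atoms: none
Why: Aluminium hydride reduction of both esters to primary alcohols; the excess and the warming to 0 °C take care of the less electrophilic, vinylogous-carbonate-like C3 ester. Benzyl and methyl ethers are inert.

Step 11
Reactants: 14 3-{2-[3,4-bis(benzyloxy)-5-methoxyphenyl]-3-(hydroxymethyl)-7-methoxybenzofuran-5-yl}propan-1-ol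
Product: 15 2-[3,4-bis(benzyloxy)-5-methoxyphenyl]-5-(3-hydroxypropyl)-7-methoxybenzofuran-3-carbaldehyde
Conditions: MnO2 (activated, excess), CH2Cl2, rt
Reagents that add atoms: none
Why: Selective oxidation of an allylic/benzylic-type alcohol: MnO2 oxidises only the carbinol conjugated to the furan π system and stops at the aldehyde. The saturated 3-hydroxypropyl alcohol is not touched.

Step 12
Reactants: 15 2-[3,4-bis(benzyloxy)-5-methoxyphenyl]-5-(3-hydroxypropyl)-7-methoxybenzofuran-3-carbaldehyde
Product: 16 Mururin C, 2-(3,4-dihydroxy-5-methoxyphenyl)-5-(3-hydroxypropyl)-7-methoxybenzofuran-3-carbaldehyde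
Conditions: BCl3 (1 M in CH2Cl2, 5 equiv), C6HMe5 (6 equiv), CH2Cl2, −78 °C; MeOH, then aq. NaHCO3
Reagents that add atoms: none
Why: Lewis-acid cleavage of aryl benzyl ethers with a non-basic cation scavenger: BCl3 activates the ether oxygens and pentamethylbenzene captures the benzyl cations (Friedel–Crafts), so the electron-rich rings are not C-benzylated. At −78 °C the aryl methyl ethers, the aldehyde and the alcohol (held as a borate and released on work-up) should survive.

## Compound list

1 | methyl 3-(4-hydroxy-3-methoxyphenyl)propanoate (methyl dihydroferulate) | COC(=O)CCc1ccc(O)c(OC)c1 | starting material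
2 | ethyl glyoxylate | CCOC(=O)C=O | starting material
3 | ethyl 2-hydroxy-2-[2-hydroxy-3-methoxy-5-(3-methoxy-3-oxopropyl)phenyl]acetate (racemic) | CCOC(=O)C(O)c1cc(CCC(=O)OC)cc(OC)c1O | intermediate
4 | methyl 3-(7-methoxy-2-oxo-2,3-dihydrobenzofuran-5-yl)propanoate (lactone, not isolated) | COC(=O)CCc1cc(OC)c2OC(=O)Cc2c1 | intermediate
5 | methyl 3-[4-hydroxy-3-methoxy-5-(2-methoxy-2-oxoethyl)phenyl]propanoate | COC(=O)CCc1cc(CC(=O)OC)c(O)c(OC)c1 | intermediate
6 | 3,4-dihydroxy-5-methoxybenzaldehyde (5-hydroxyvanillin) | COc1cc(C=O)cc(O)c1O | starting material
7 | 3,4-bis(benzyloxy)-5-methoxybenzaldehyde | COc1cc(C=O)cc(OCc2ccccc2)c1OCc1ccccc1 | intermediate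
8 | [3,4-bis(benzyloxy)-5-methoxyphenyl]methanol | COc1cc(CO)cc(OCc2ccccc2)c1OCc1ccccc1 | intermediate
9 | 1,2-bis(benzyloxy)-5-(bromomethyl)-3-methoxybenzene | COc1cc(CBr)cc(OCc2ccccc2)c1OCc1ccccc1 | intermediate
10 | methyl 3-[4-{[3,4-bis(benzyloxy)-5-methoxybenzyl]oxy}-3-methoxy-5-(2-methoxy-2-oxoethyl)phenyl]propanoate | COC(=O)CCc1cc(CC(=O)OC)c(OCc2cc(OC)c(OCc3ccccc3)c(OCc3ccccc3)c2)c(OC)c1 | intermediate
11 | methyl 3-[4-{[3,4-bis(benzyloxy)-5-methoxybenzyl]oxy}-3-(1-diazo-2-methoxy-2-oxoethyl)-5-methoxyphenyl]propanoate | COC(=O)CCc1cc(OC)c(OCc2cc(OC)c(OCc3ccccc3)c(OCc3ccccc3)c2)c(C(=[N+]=[N-])C(=O)OC)c1 | intermediate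
12 | methyl (2R*,3S*)-2-[3,4-bis(benzyloxy)-5-methoxyphenyl]-7-methoxy-5-(3-methoxy-3-oxopropyl)-2,3-dihydrobenzofuran-3-carboxylate (cis, racemic, one enantiomer drawn) | COC(=O)[C@@H]1[C@H](c2cc(OC)c(OCc3ccccc3)c(OCc3ccccc3)c2)Oc2c(OC)cc(CCC(=O)OC)cc21 | intermediate
13 | methyl 2-[3,4-bis(benzyloxy)-5-methoxyphenyl]-7-methoxy-5-(3-methoxy-3-oxopropyl)benzofuran-3-carboxylate | COC(=O)CCc1cc(OC)c2oc(-c3cc(OC)c(OCc4ccccc4)c(OCc4ccccc4)c3)c(C(=O)OC)c2c1 | intermediate
14 | 3-{2-[3,4-bis(benzyloxy)-5-methoxyphenyl]-3-(hydroxymethyl)-7-methoxybenzofuran-5-yl}propan-1-ol | OCCCc1cc(OC)c2oc(-c3cc(OC)c(OCc4ccccc4)c(OCc4ccccc4)c3)c(CO)c2c1 | intermediate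
15 | 2-[3,4-bis(benzyloxy)-5-methoxyphenyl]-5-(3-hydroxypropyl)-7-methoxybenzofuran-3-carbaldehyde | OCCCc1cc(OC)c2oc(-c3cc(OC)c(OCc4ccccc4)c(OCc4ccccc4)c3)c(C=O)c2c1 | intermediate
16 | Mururin C, 2-(3,4-dihydroxy-5-methoxyphenyl)-5-(3-hydroxypropyl)-7-methoxybenzofuran-3-carbaldehyde | COc1cc(-c2oc3c(OC)cc(CCCO)cc3c2C=O)cc(O)c1O | target

## Step count and least certain steps

Total step count: 12. Longest linear sequence: 10 steps (from 6 through steps 3, 4, 5, 6, 7, 8, 9, 10, 11 and 12); the ring A branch from 1 runs 9 steps.

Step 8 (key step). The most likely failure is that bimolecular carbene dimerisation or O–H insertion of moisture outruns the intramolecular insertion, or that the carbene attacks the electron-rich ring C instead of the ether C–H bond. The fallback assembles the same C2–C3–O1 unit at the carbonyl level and sets out from aldehyde 7 and lactone 4, which is isolated after the silane stage of step 2 for this purpose. Aldehyde 7 is oxidised (NaClO2, NaH2PO4, 2-methyl-2-butene, t-BuOH/H2O) to 3,4-bis(benzyloxy)-5-methoxybenzoic acid F1. This is converted with (COCl)2 and catalytic DMF into 3,4-bis(benzyloxy)-5-methoxybenzoyl chloride F2. Lactone 4 is aroylated with F2 (Et3N, catalytic DMAP, CH2Cl2; O-acylation followed by acyl transfer to carbon) to methyl 3-{3-[3,4-bis(benzyloxy)-5-methoxybenzoyl]-7-methoxy-2-oxo-2,3-dihydrobenzofuran-5-yl}propanoate F3, the same structure as A6. HCl in methanol at reflux then opens the lactone and cyclodehydrates to 13, where the route is rejoined.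

Step 1. The likely failures are attack para to the methoxy group when the titanium phenoxide chelate is incompletely formed, and a second Friedel–Crafts alkylation in which the product carbinol ionises and captures another arene. The fallback uses phenolate C-alkylation, which can only go ortho because the para position is blocked. It sets out from 1: aqueous glyoxylic acid in NaOH saponifies the methyl ester and alkylates the phenolate in the same pot to give 3-{3-[carboxy(hydroxy)methyl]-4-hydroxy-5-methoxyphenyl}propanoic acid F4. SnCl2·2H2O in hot concentrated HCl removes the benzylic hydroxyl to give 3-[3-(carboxymethyl)-4-hydroxy-5-methoxyphenyl]propanoic acid F5 (its lactone would behave the same way in the next operation). Esterification in MeOH with H2SO4 returns to the route at 5.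

Step 2. The likely failures are incomplete ionisation of the carbinol, which is deactivated by the neighbouring ester, and capture of the cation by a second electron-rich arene before the silane reacts. The fallback replaces ionic hydride transfer by heterogeneous hydrogenolysis. It sets out from 3: H2 over Pd/C (palladium on carbon) in AcOH with catalytic H2SO4 at 50 °C cleaves the benzylic C–O bond, the acid closes lactone 4, and the methanolysis of step 2 then returns to the route at 5. No compound outside the compound list is made (F0).

Step 9. The likely failures are sluggish hydride abstraction at C2 because of the adjacent ester, and competing oxidation at the benzyl ether CH2 groups with loss of a protecting group. The fallback uses enolate selenation and syn-elimination and sets out from 12. LiN(SiMe3)2 in THF at −78 °C forms the C3 enolate, and PhSeBr adds anti to the C2 aryl group to give methyl 2-[3,4-bis(benzyloxy)-5-methoxyphenyl]-7-methoxy-5-(3-methoxy-3-oxopropyl)-3-(phenylselanyl)-2,3-dihydrobenzofuran-3-carboxylate F6 (selenium trans to the C2 aryl group and therefore cis to C2–H, racemic). H2O2 in CH2Cl2/pyridine at 0 °C gives the selenoxide, which eliminates with the syn C2–H to return to the route at 13.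

Step 12. The likely failures are cleavage of a methyl ether next to the freshly liberated, boron-bound catechol, condensation of the Lewis acid with the aldehyde and the alcohol, and air oxidation of the free catechol during work-up. The fallback removes the benzyl groups where nothing reducible is present and sets out from 13. H2 over Pd/C in EtOAc/MeOH gives methyl 2-(3,4-dihydroxy-5-methoxyphenyl)-7-methoxy-5-(3-methoxy-3-oxopropyl)benzofuran-3-carboxylate F7. TBSCl and imidazole in DMF give methyl 2-[3,4-bis(tert-butyldimethylsilyloxy)-5-methoxyphenyl]-7-methoxy-5-(3-methoxy-3-oxopropyl)benzofuran-3-carboxylate F8. i-Bu2AlH as in step 10 gives 3-{2-[3,4-bis(tert-butyldimethylsilyloxy)-5-methoxyphenyl]-3-(hydroxymethyl)-7-methoxybenzofuran-5-yl}propan-1-ol F9. MnO2 as in step 11 gives 2-[3,4-bis(tert-butyldimethylsilyloxy)-5-methoxyphenyl]-5-(3-hydroxypropyl)-7-methoxybenzofuran-3-carbaldehyde F10. Bu4NF buffered with AcOH in THF at 0 °C removes the silyl groups and arrives at 16.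

## Further compounds

F1 | step 8 | 3,4-bis(benzyloxy)-5-methoxybenzoic acid | COc1cc(C(=O)O)cc(OCc2ccccc2)c1OCc1ccccc1
F2 | step 8 | 3,4-bis(benzyloxy)-5-methoxybenzoyl chloride | COc1cc(C(=O)Cl)cc(OCc2ccccc2)c1OCc1ccccc1
F3 | step 8 | methyl 3-{3-[3,4-bis(benzyloxy)-5-methoxybenzoyl]-7-methoxy-2-oxo-2,3-dihydrobenzofuran-5-yl}propanoate (racemic, enolisable) | COC(=O)CCc1cc(OC)c2OC(=O)C(C(=O)c3cc(OC)c(OCc4ccccc4)c(OCc4ccccc4)c3)c2c1
F4 | step 1 | 3-{3-[carboxy(hydroxy)methyl]-4-hydroxy-5-methoxyphenyl}propanoic acid (racemic) | OC(=O)CCc1cc(OC)c(O)c(C(O)C(=O)O)c1
F5 | step 1 | 3-[3-(carboxymethyl)-4-hydroxy-5-methoxyphenyl]propanoic acid | OC(=O)CCc1cc(OC)c(O)c(CC(=O)O)c1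
F0 | step 2 | none | none
F6 | step 9 | methyl 2-[3,4-bis(benzyloxy)-5-methoxyphenyl]-7-methoxy-5-(3-methoxy-3-oxopropyl)-3-(phenylselanyl)-2,3-dihydrobenzofuran-3-carboxylate (selenium trans to the C2 aryl group, racemic, one enantiomer drawn) | COC(=O)[C@]1([Se]c2ccccc2)[C@H](c2cc(OC)c(OCc3ccccc3)c(OCc3ccccc3)c2)Oc2c(OC)cc(CCC(=O)OC)cc21
F7 | step 12 | methyl 2-(3,4-dihydroxy-5-methoxyphenyl)-7-methoxy-5-(3-methoxy-3-oxopropyl)benzofuran-3-carboxylate | COC(=O)CCc1cc(OC)c2oc(-c3cc(OC)c(O)c(O)c3)c(C(=O)OC)c2c1
F8 | step 12 | methyl 2-[3,4-bis(tert-butyldimethylsilyloxy)-5-methoxyphenyl]-7-methoxy-5-(3-methoxy-3-oxopropyl)benzofuran-3-carboxylate | COC(=O)CCc1cc(OC)c2oc(-c3cc(OC)c(O[Si](C)(C)C(C)(C)C)c(O[Si](C)(C)C(C)(C)C)c3)c(C(=O)OC)c2c1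
F9 | step 12 | 3-{2-[3,4-bis(tert-butyldimethylsilyloxy)-5-methoxyphenyl]-3-(hydroxymethyl)-7-methoxybenzofuran-5-yl}propan-1-ol | OCCCc1cc(OC)c2oc(-c3cc(OC)c(O[Si](C)(C)C(C)(C)C)c(O[Si](C)(C)C(C)(C)C)c3)c(CO)c2c1
F10 | step 12 | 2-[3,4-bis(tert-butyldimethylsilyloxy)-5-methoxyphenyl]-5-(3-hydroxypropyl)-7-methoxybenzofuran-3-carbaldehyde | OCCCc1cc(OC)c2oc(-c3cc(OC)c(O[Si](C)(C)C(C)(C)C)c(O[Si](C)(C)C(C)(C)C)c3)c(C=O)c2c1
A1 | alternative 1 | tert-butyl[3-(7-methoxybenzofuran-5-yl)propoxy]dimethylsilane | COc1cc(CCCO[Si](C)(C)C(C)(C)C)cc2ccoc12
A2 | alternative 1 | 2-[3-methoxy-4,5-bis(methoxymethoxy)phenyl]-4,4,5,5-tetramethyl-1,3,2-dioxaborolane | COCOc1cc(B2OC(C)(C)C(C)(C)O2)cc(OC)c1OCOC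
A3 | alternative 1 | tert-butyl[3-(3-(dimethoxymethyl)-7-methoxy-2-[3-methoxy-4,5-bis(methoxymethoxy)phenyl]benzofuran-5-yl)propoxy]dimethylsilane | COC(OC)c1c(-c2cc(OC)c(OCOC)c(OCOC)c2)oc2c(OC)cc(CCCO[Si](C)(C)C(C)(C)C)cc12
A4 | alternative 2 | (E)-4-{5-[3,4-bis(benzyloxy)-5-methoxyphenyl]furan-3-yl}-3-(methoxycarbonyl)but-3-enoic acid | COC(=O)/C(=C/c1coc(-c2cc(OC)c(OCc3ccccc3)c(OCc3ccccc3)c2)c1)CC(=O)O
A5 | alternative 2 | methyl 7-acetoxy-2-[3,4-bis(benzyloxy)-5-methoxyphenyl]benzofuran-5-carboxylate | COC(=O)c1cc(OC(C)=O)c2oc(-c3cc(OC)c(OCc4ccccc4)c(OCc4ccccc4)c3)cc2c1
A6 | alternative 3 | methyl 3-{3-[3,4-bis(benzyloxy)-5-methoxybenzoyl]-7-methoxy-2-oxo-2,3-dihydrobenzofuran-5-yl}propanoate | COC(=O)CCc1cc(OC)c2OC(=O)C(C(=O)c3cc(OC)c(OCc4ccccc4)c(OCc4ccccc4)c3)c2c1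
A7 | alternative 3 | methyl 2-[3,4-bis(benzyloxy)-5-methoxyphenyl]-7-methoxy-5-(3-methoxy-3-oxopropyl)benzofuran-3-carboxylate | COC(=O)CCc1cc(OC)c2oc(-c3cc(OC)c(OCc4ccccc4)c(OCc4ccccc4)c3)c(C(=O)OC)c2c1
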